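Which of these flasks holds the most target at the end, and how much?

| flask | starting material | partner | second substrate | protic impurity | precatalyst | temperature | remark | time |
|---|---|---|---|---|---|---|---|---|
| birch | 0.10 M | 0.060 M | 0.050 M | 0.010 M | 1 mM | 95 °C | run made earlier |  |
| cedar | 0.10 M | 0.14 M | 0.050 M | 0.010 M | 1 mM | 128 °C | run made earlier |  |
| winter | 0.10 M | 0.0900 M | 0.0500 M | 0.0100 M | 1.0 mM | 140 °C |  | 5.0 min |
| summer | 0.10 M | 0.0900 M | 0.0500 M | 0.0100 M | 1.0 mM | 80 °C |  | 5.0 min |
| dusk | 0.10 M | 0.0900 M | 0.0500 M | 0.0100 M | 1.0 mM | 110 °C |  | 5.0 min |
| noon | 0.10 M | 0.0900 M | 0.0500 M | 0.0100 M | 1.0 mM |  | at 140 °C until 2.5 min, from then on at 80 °C | 5.0 min |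

| run | time / min | target / % | starting material / % |
|---|---|---|---|
| birch | 2.50 | 2.1 | 97.9 |
| birch | 4.00 | 4.4 | 96.5 |
| birch | 8.00 | 9.3 | 90.1 |
| birch | 15.0 | 21.4 | 77.9 |
| birch | 30.0 | 34.4 | 65.5 |
| cedar | 1.33 | 23.0 | 76.5 |
| cedar | 2.50 | 45.5 | 55.4 |
| cedar | 4.00 | 63.1 | 37.4 |
| cedar | 5.00 | 70.9 | 30.1 |

(scatter of a reading: 0.5 percentage points)

* which flask leads in amount of target, in percent of the starting material charged ("all alike" within 1.5 percentage points) (winter / summer / dusk / noon / all alike)
* how much target is there at the end, in percent of the starting material charged: winter
* how much target is there at the end, in percent of the starting material charged: summer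
* how much target is there at the end, in percent of the starting material charged: dusk
* how much target is there at the end, in percent of the starting material charged: noon

- what was read earlier has a scatter of 0.5 percentage points, one standard deviation
- steps under discussion: starting material + partner + catalyst -> catalyst + target; second substrate + partner + catalyst -> catalyst + second product; partner + precatalyst -> catalyst + spent reagent; second substrate + protic impurity -> quenched substrate

Starting material and partner are consumed together, and birch makes target faster between 8.00 min and 15.0 min than over its first 4.00 min, so one pseudo-first-order constant does not describe birch. So I replace the curve by its mean. Let B̄ be the mean of the partner charge and what remains of it once the final target has taken its share. The mean constant κ is the natural logarithm of starting material charged over starting material left, divided by B̄ and the time. From its last reading, cedar gives 2.30 /M/min, and from its last reading, birch gives 0.330 /M/min. Taking ln κ as straight in temperature between these runs, κ is 4.65 /M/min at 140 °C, 0.796 /M/min at 110 °C and 0.136 /M/min at 80 °C.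

The ladder is the time 1/(κ·charge of partner) held against the 5.0 min allowed. Winter's rung is 2.39 min, shorter than the run. Dusk's is 14.0 min and summer's 81.5 min, both longer. Noon spends 2.5 min on winter's rung, then sits on summer's. Adding time over rung gives exposures of 2.09 for winter, 1.08 for noon, 0.358 for dusk and 0.0614 for summer, which is my order. Full charge overstates partner, so I check that error. Exposure alone means 87.7 % target in winter, but one pass with the mean partner brings this to 65.8 %. For dusk, 30.1 % becomes 25.8 %.

The forecast names winter, with 60 % for winter, 43 % for noon, 26 % for dusk and 3 % for summer, adding that “winter is the least certain”. My winter figure stands above its number.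

The flasks give 57.3 % in winter, 42.4 % in noon, 24.7 % in dusk and 2.81 % in summer, so winter leads noon by 15 percentage points.

    starting material + partner + catalyst → catalyst + target (k = 12.0 /M²/s, Ea = 51.0 kJ/mol)
    second substrate + partner + catalyst → catalyst + second product (k = 20.0 /M²/s, Ea = 35.0 kJ/mol)
    partner + precatalyst → catalyst + spent reagent (k = 0.00720 /M/s, Ea = 53.0 kJ/mol)
    second substrate + protic impurity → quenched substrate (k = 0.640 /M/s, Ea = 72.0 kJ/mol)
    (constants at 80 °C)

By the same definition, winter's result gives κ = 2.77 /M/min, below the 4.65 /M/min extrapolated from cedar's 2.30 /M/min, while dusk's gives 0.730 /M/min against the interpolated 0.796 /M/min. In winter the quench of second substrate by protic impurity had 100 % of its turnover up to 5.0 min behind it at 0.500 min, while at 1.00 min target formation had 25 % and second-product formation 23 % of theirs behind them. Target and second product went on forming side by side, and at 5.00 min winter held 14.4 % of its partner charge.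

The earlier runs and the new flask are calculated on assumed constants.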